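## Retrosynthetic overview
1. The target is cut at C1'–C2' (benzyl–alkenyl) into an (E)-alkenylalane and a 4-silyloxy o-quinone methide. Re-aromatisation in the bond-forming event gives the hydroquinone level directly, with no phenol protecting groups.
2. The o-quinone methide comes from vinylogous enolisation of one of the two equivalent methyl groups of C2v-symmetric 2,6-dimethyl-1,4-benzoquinone. The quinone comes from aerobic dearomatising oxidation of 2,6-dimethylphenol.
3. The alkenylalane comes from Negishi syn-methylalumination of an (S)-homopropargylic alcohol, which brings in the C3' methyl and fixes the 2'E alkene.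
4. The (S)-alkynol comes from catalytic asymmetric propargylation (C4'–C5') of (2E,6E)-farnesal, made from (2E,6E)-farnesol. This sets the only stereocentre.
5. No ring is built. The single carbocycle comes from the phenol, is dearomatised (quinone, then quinone methide) and is re-aromatised in the last C–C bond formation.

Assumption: (2E,6E)-farnesol, allenylboronic acid pinacol ester and (S)-TRIP phosphoric acid are bought; side-chain carbons are numbered C1' to C16' from the ring, and the stereocentre C5' of the given SMILES is (S).

## Route

Step 1
Reactants: 1 2,6-dimethylphenol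
Product: 2 2,6-dimethyl-1,4-benzoquinone
Conditions: O2 (1 atm), Co(salen) (C16H14CoN2O2, 5 mol %), DMF, 23 °C
Reagents that add atoms: dioxygen, O=O
Why: This is an aerobic oxidative dearomatisation of a phenol (salcomine-type oxidation) in which both ortho positions are blocked, so the cobalt-bound superoxide oxygenates the phenoxyl radical at the free para carbon and loss of water gives the symmetric quinone, with DMF suppressing C–C coupling to the diphenoquinone and no stereocentre formed.

Step 2
Reactants: 3 (2E,6E)-farnesol
Product: 4 (2E,6E)-farnesal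
Conditions: [Cu(MeCN)4]OTf (5 mol %), 2,2'-bipyridine (5 mol %), TEMPO (5 mol %), N-methylimidazole (10 mol %), air, MeCN, 23 °C
Reagents that add atoms: none
Why: This Stahl-type copper/nitroxyl aerobic oxidation is selective for the primary allylic alcohol, stops at the aldehyde and is mild enough to leave the 2E enal geometry and the isolated trisubstituted alkenes untouched.

Step 3
Reactants: 4 (2E,6E)-farnesal; 5 allenylboronic acid pinacol ester
Product: 7 (4S,5E,9E)-6,10,14-trimethylpentadeca-5,9,13-trien-1-yn-4-ol, via pinacol borate ester 6 (not isolated)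
Conditions: 5 (1.5 equiv), (S)-TRIP phosphoric acid (10 mol %), 4 Å MS, toluene, −20 °C; aq. NaHCO3 work-up
Reagents that add atoms: none
Why: In this chiral-phosphoric-acid-catalysed allenylboration (asymmetric propargylation, SE2' through a closed six-membered transition state) the (S)-acid hydrogen-bonds to a boronate oxygen and the formyl H and exposes the Si face of the enal, which gives the (S)-carbinol by exclusive 1,2-addition (mirror image of the established (R)-acid to (R)-carbinol sense for aryl and alkenyl aldehydes), and borate 6 is hydrolysed on work-up.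

Step 4
Reactants: 2 2,6-dimethyl-1,4-benzoquinone; 7 (4S,5E,9E)-6,10,14-trimethylpentadeca-5,9,13-trien-1-yn-4-ol
Product: 12 2-[(2E,5S,6E,10E)-5-hydroxy-3,7,11,15-tetramethylhexadeca-2,6,10,14-tetraen-1-yl]-6-methylbenzene-1,4-diol, via alkenylalane 8 (not isolated), via lithium dienolate 9 (not isolated), via silyloxy o-quinone methide 10 (not isolated), via aluminium phenoxide 11 (not isolated)
Conditions: (a) 7, AlMe3 (3.0 equiv), Cp2ZrCl2 (0.25 equiv), CH2Cl2, 0 to 23 °C, then volatiles off in vacuo, toluene; (b) 2 (1.4 equiv) added to LiN(SiMe3)2 (1.4 equiv), Et2O–toluene, −78 °C; (c) solution (b) added over 1 h to solution (a) + Me3SiOTf (1.5 equiv), −78 °C; (d) MeOH, then degassed aq. potassium sodium tartrate/citric acid, 0 °C, under Ar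
Reagents that add atoms: AlMe3, C[Al](C)C (the C3' methyl); Me3SiOTf, C[Si](C)(C)OS(=O)(=O)C(F)(F)F, and LiN(SiMe3)2, [Li+].C[Si](C)(C)[N-][Si](C)(C)C (atoms carried only by 9 to 11, lost on work-up)
Why: Proposed new method: Zr-catalysed syn-carboalumination (Negishi) fixes the 2'E alkene as alane 8, while vinylogous deprotonation of one of the two equivalent methyl groups of 2 (both are β-methyls of the C4 enone, as in the lateral lithiation of 2,6-dimethyl-4-pyrone) followed by O4-silylation releases the locked s-cis enone 10 at low stationary concentration in the presence of 8, whose Lewis-acidic aluminium binds the C1 carbonyl oxygen and delivers the alkenyl group with retention through a six-membered transition state driven by re-aromatisation; the closest known reaction types are the base-induced p-quinone to o-quinone methide tautomerisation, the Hooz-type 1,4-addition of alkenylalanes to s-cis enones and the addition of Grignard or alkenylboron reagents to o-quinone methides, and the C5' stereocentre rides through as its aluminium alkoxide with no new stereocentre formed.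

## Compound list
1 | 2,6-dimethylphenol | Cc1cccc(C)c1O | starting material
2 | 2,6-dimethyl-1,4-benzoquinone | CC1=CC(=O)C=C(C)C1=O | intermediate
3 | (2E,6E)-farnesol | CC(C)=CCC/C(C)=C/CC/C(C)=C/CO | starting material
4 | (2E,6E)-farnesal | CC(C)=CCC/C(C)=C/CC/C(C)=C/C=O | intermediate
5 | allenylboronic acid pinacol ester (4,4,5,5-tetramethyl-2-propadienyl-1,3,2-dioxaborolane) | C=C=CB1OC(C)(C)C(C)(C)O1 | starting material
6 | pinacol borate ester of (S)-alkynol 7 (not isolated) | CC(C)=CCC/C(C)=C/CC/C(C)=C/[C@@H](OB1OC(C)(C)C(C)(C)O1)CC#C | intermediate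
7 | (4S,5E,9E)-6,10,14-trimethylpentadeca-5,9,13-trien-1-yn-4-ol | CC(C)=CCC/C(C)=C/CC/C(C)=C/[C@@H](O)CC#C | intermediate
8 | dimethyl[(1E,4S,5E,9E)-4-(dimethylalumanyloxy)-2,6,10,14-tetramethylpentadeca-1,5,9,13-tetraen-1-yl]alumane (not isolated) | CC(C)=CCC/C(C)=C/CC/C(C)=C/[C@@H](O[Al](C)C)C/C(C)=C/[Al](C)C | intermediate
9 | lithium 5-methyl-3-methylidene-4-oxocyclohexa-1,5-dien-1-olate (not isolated) | [Li+].[O-]C1=CC(=C)C(=O)C(C)=C1 | intermediate
10 | 2-methyl-6-methylidene-4-(trimethylsilyloxy)cyclohexa-2,4-dien-1-one (not isolated) | C=C1C=C(O[Si](C)(C)C)C=C(C)C1=O | intermediate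
11 | 4-O-trimethylsilyl ether of 12 as its O1-phenoxide and O5'-alkoxide of dimethylaluminium (not isolated) | CC(C)=CCC/C(C)=C/CC/C(C)=C/[C@@H](O[Al](C)C)C/C(C)=C/Cc1cc(O[Si](C)(C)C)cc(C)c1O[Al](C)C | intermediate
12 | 2-[(2E,5S,6E,10E)-5-hydroxy-3,7,11,15-tetramethylhexadeca-2,6,10,14-tetraen-1-yl]-6-methylbenzene-1,4-diol (CNP0314458.1) | CC(C)=CCC/C(C)=C/CC/C(C)=C/[C@@H](O)C/C(C)=C/Cc1cc(O)cc(C)c1O | target

## Step count and risks
Total step count: 4. Longest linear sequence: 3 (3 → 4 → 7 → 12); step 1 runs in parallel.

The three steps most likely to fail are given below, most risky first.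

**Step 4.**
- The amide base may trigger self-condensation of 2 instead of clean enolisation. It is too bulky to add to the quinone and too poor a reductant for electron transfer, and adding 2 into the base keeps free quinone away from 9.
- Compound 10 may dimerise before it meets 8, which is why 9 is added slowly into 8 and Me3SiOTf.
- A methyl group may transfer in place of the alkenyl group, which is why AlMe3 is stripped and 2 is used in excess.
- The allylic, homopropargylic aluminium alkoxide has to survive the carboalumination, so that stage is kept at or below 23 °C.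

The fallback sets out from 2 and from 8 (made from 7 as before) and comes back at 12. It makes the same benzyl–alkenyl bond by cross-coupling instead of conjugate addition. Reductive acetylation of 2 (Zn, Ac2O) gives 2,6-dimethylbenzene-1,4-diyl diacetate F1. Wohl–Ziegler bromination with one equivalent of NBS (AIBN, PhCF3, 80 °C) functionalises one of the two equivalent methyl groups to give 2-(bromomethyl)-6-methylbenzene-1,4-diyl diacetate F2. Negishi coupling of F2 with 8 under Pd(PPh3)4 (zerovalent palladium, THF, 23 °C) proceeds with retention of alkene geometry to give the 1,4-di-O-acetate of the target F3. K2CO3 in degassed MeOH then gives 12.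

**Step 3.** A β,β-disubstituted enal is a less tested substrate, and the ee may fall short of a single enantiomer. The fallback sets out from 4 and comes back at 7, and it uses resolution instead of asymmetric catalysis. Barbier propargylation (propargyl bromide, Zn, THF/aq. NH4Cl) gives racemic (5E,9E)-6,10,14-trimethylpentadeca-5,9,13-trien-1-yn-4-ol F4. Lipase-catalysed acylation (Pseudomonas cepacia lipase or CAL-B, vinyl acetate, hexane, 30 °C, run to just over 50 % conversion) follows the Kazlauskas preference. The alkenyl chain acts as the large group and propargyl as the medium group. The (R)-enantiomer is therefore converted into (4R,5E,9E)-6,10,14-trimethylpentadeca-5,9,13-trien-1-yn-4-yl acetate F5, and (S)-7 remains unreacted and is separated on silica. The same enzymatic step can polish scalemic 7 from step 3.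

**Step 1.** Radical C–C coupling to the tetramethyldiphenoquinone or C–O polymerisation can erode the yield. The fallback sets out from 1 and comes back at 2, and it uses a two-electron dearomatisation instead of a radical one. PhI(OAc)2 (2.1 equiv) in MeOH at 0 °C gives 4,4-dimethoxy-2,6-dimethylcyclohexa-2,5-dien-1-one F6, and dilute aqueous oxalic acid in THF hydrolyses the ketal to 2.

## Further compounds
F1 | step 4 | 2,6-dimethylbenzene-1,4-diyl diacetate | CC(=O)Oc1cc(C)c(OC(C)=O)c(C)c1
F2 | step 4 | 2-(bromomethyl)-6-methylbenzene-1,4-diyl diacetate | CC(=O)Oc1cc(C)c(OC(C)=O)c(CBr)c1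
F3 | step 4 | 2-[(2E,5S,6E,10E)-5-hydroxy-3,7,11,15-tetramethylhexadeca-2,6,10,14-tetraen-1-yl]-6-methylbenzene-1,4-diyl diacetate | CC(C)=CCC/C(C)=C/CC/C(C)=C/[C@@H](O)C/C(C)=C/Cc1cc(OC(C)=O)cc(C)c1OC(C)=O
F4 | step 3 | racemic (5E,9E)-6,10,14-trimethylpentadeca-5,9,13-trien-1-yn-4-ol | CC(C)=CCC/C(C)=C/CC/C(C)=C/C(O)CC#C
F5 | step 3 | (4R,5E,9E)-6,10,14-trimethylpentadeca-5,9,13-trien-1-yn-4-yl acetate | CC(C)=CCC/C(C)=C/CC/C(C)=C/[C@H](OC(C)=O)CC#C
F6 | step 1 | 4,4-dimethoxy-2,6-dimethylcyclohexa-2,5-dien-1-one | COC1(OC)C=C(C)C(=O)C(C)=C1
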